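**Plan**

1. Retrosynthesis: after removal of the benzyl ethers and the diphenylmethylene ketal, ring C of the lower unit is cut at both O1–C2 and C4–C4a, giving phenol 17 and cis-epoxy aldehyde 21. Phenol 17 is then cut at its C3 carbinol (from the ketone, from hydroboration of a 4H-chromene), at C2–C1' (aryllithium plus lactone) and at the interflavanyl C4–C6 bond (arylboronic acid plus coumarin).
2. Forward: the pyranone ring of daphnetin is arylated at C4, opened by the ring-B aryllithium, re-closed as the 4H-chromene (upper ring C) and oxygenated at C3. Ring C of the lower unit is closed last, in step 14, by a [3+3] union of 17 and 21; hydrogenolysis ends the route.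
3. Enabling feature: ring A of the lower unit is a pyrogallol ring. Its O1 hydroxyl is the only free phenol of 17, its single free ortho carbon is C4a, its para carbon (C6) already carries the upper unit, and C2 is benzylic to the electron-rich ring B. Phenoxide-directed C-attack can therefore only form C4–C4a, and only O1 can reach C2 through a six-membered transition state.
4. Stereochemistry: upper C4 comes from the rhodium/(R)-SEGPHOS conjugate addition. Upper C2 and C3 follow from C4 by substrate control (hydroboration, then ketone reduction from the face opposite both aryl groups, all-cis). Lower C2 and C3 come from the Jacobsen epoxide (C2 inverted on ring closure, C3 retained), and lower C4 from magnesium chelation in step 14.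
5. Helpers: benzyl ethers, the diphenylmethylene ketal (sets O1 apart from O7/O8 of the lower ring A) and a TIPS ether (steers the lithiation and masks O1 until step 10); they are removed in steps 10 and 15.

Key step: step 14

Remark: flavan numbering is used for both units (O1, C2, C3, C4, C4a, C5 to C8, C8a; ring B primed); the upper unit is the 4-arylflavan-3-ol, the lower unit the flavan-3,4-diol.
Remark: ArB = 3,4-bis(benzyloxy)phenyl; ArT = 2,2-diphenyl-7-[tri(propan-2-yl)silyloxy]-1,3-benzodioxol-4-yl; TIPS = tri(propan-2-yl)silyl.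
Remark: the CIP label of the interflavanyl carbon reads R in 8 and 25 and S in 11 to 17 and 22 to 24 only because the ranking of its substituents changes; its spatial arrangement is the same throughout.
Remark: 1, 3, 9 and 18 are taken as commercial.

**Step 1**
Reactants: 1 7,8-dihydroxy-2H-chromen-2-one (daphnetin)
Product: 2 7,8-bis(benzyloxy)-2H-chromen-2-one
Conditions: BnBr (2.4 equiv), K2CO3, DMF, 60 °C
Reagents that add atoms: benzyl bromide, BrCc1ccccc1
Why: Williamson etherification of the two phenols of the coumarin; no stereocenter is involved.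

**Step 2**
Reactants: 3 benzene-1,2,3-triol (pyrogallol)
Product: 4 2,2-diphenyl-1,3-benzodioxol-4-ol
Conditions: Ph2CCl2 (1.1 equiv), neat, 170 °C
Reagents that add atoms: dichlorodiphenylmethane, ClC(Cl)(c1ccccc1)c1ccccc1
Why: ketalization by double substitution on the gem-dichloride; only two adjacent hydroxyls can close the five-membered dioxole, so one phenol (the future O1 of the lower unit) stays free.

**Step 3**
Reactants: 4 2,2-diphenyl-1,3-benzodioxol-4-ol
Product: 5 [(2,2-diphenyl-1,3-benzodioxol-4-yl)oxy]tri(propan-2-yl)silane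
Conditions: (Me2CH)3SiCl, imidazole, DMF, 25 °C
Reagents that add atoms: chlorotri(propan-2-yl)silane, CC(C)[Si](Cl)(C(C)C)C(C)C
Why: silylation of the phenol; the bulky silyl ether is a poor director for lithiation and is removable by fluoride.

**Step 4**
Reactants: 5 [(2,2-diphenyl-1,3-benzodioxol-4-yl)oxy]tri(propan-2-yl)silane
Product: 7 ArT-boronic acid {2,2-diphenyl-7-[tri(propan-2-yl)silyloxy]-1,3-benzodioxol-4-yl}boronic acid, via aryllithium 6 (not isolated)
Conditions: EtMeCHLi, TMEDA, THF, −78 °C; B(OMe)3, −78 → 25 °C; 1 M HCl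
Reagents that add atoms: trimethyl borate, COB(OC)OC; water, O
Why: directed ortho-metalation, in which the dioxole oxygen directs lithiation to the ring carbon para to the silyloxy group while the TIPS group shields its own ortho position; borylation and hydrolysis give the boronic acid.

**Step 5**
Reactants: 2 7,8-bis(benzyloxy)-2H-chromen-2-one; 7 ArT-boronic acid
Product: 8 (4R)-7,8-bis(benzyloxy)-4-ArT-chroman-2-one
Conditions: 7 (3 equiv), Rh(acac)(C2H4)2 (3 mol%), (R)-SEGPHOS (3.3 mol%), 1,4-dioxane–H2O (10:1), 60 °C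
Reagents that add atoms: none
Why: Hayashi–Miyaura asymmetric 1,4-addition of an arylboronic acid to a coumarin; the aryl–rhodium species (monovalent rhodium) bearing (R)-SEGPHOS adds to one face of C3=C4 and sets C4 (R), the sense expected for 4-arylchroman-2-ones.

**Step 6**
Reactants: 8 (4R)-7,8-bis(benzyloxy)-4-ArT-chroman-2-one; 9 4-bromo-1,2-bis(benzyloxy)benzene
Product: 11 (3S)-3-[3,4-bis(benzyloxy)-2-hydroxyphenyl]-1-ArB-3-ArT-propan-1-one, via aryllithium 10 (not isolated)
Conditions: 9, n-BuLi, THF, −78 °C; then 8, −78 °C; H2O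
Reagents that add atoms: none
Why: bromine–lithium exchange followed by single addition of the aryllithium to the aryl lactone at −78 °C; ring opening leaves a lithium phenoxide and an electron-rich aryl ketone that resists a second addition, and the stereocenter is untouched.

**Step 7**
Reactants: 11 (3S)-3-[3,4-bis(benzyloxy)-2-hydroxyphenyl]-1-ArB-3-ArT-propan-1-one
Product: 12 (4S)-7,8-bis(benzyloxy)-2-ArB-4-ArT-4H-chromene
Conditions: p-TsOH·H2O (5 mol%), 4 Å molecular sieves, toluene, 60 °C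
Reagents that add atoms: none
Why: acid-catalysed cyclodehydration of the 2'-hydroxydihydrochalcone (hemiketal, then loss of water) re-closes ring C of the upper unit as its enol ether; C4 is not involved.

**Step 8**
Reactants: 12 (4S)-7,8-bis(benzyloxy)-2-ArB-4-ArT-4H-chromene
Product: 14 (2R,3S,4S)-7,8-bis(benzyloxy)-2-ArB-4-ArT-chroman-3-ol (2,3-trans-3,4-trans), via C3-borane 13 (not isolated)
Conditions: BH3·SMe2, THF, 0 → 25 °C; then NaOH (aq), H2O2, 0 °C
Reagents that add atoms: hydrogen peroxide, OO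
Why: hydroboration–oxidation of the cyclic enol ether; boron adds to C3 and hydrogen to C2 in a syn fashion from the face opposite the C4 aryl group, so C2 (R) and C3 (S) are set by C4 (2,4-cis aryl groups, 3-OH trans to both), and oxidation proceeds with retention.

**Step 9**
Reactants: 14 (2R,3S,4S)-7,8-bis(benzyloxy)-2-ArB-4-ArT-chroman-3-ol
Product: 15 (2R,4S)-7,8-bis(benzyloxy)-2-ArB-4-ArT-chroman-3-one (2,4-cis)
Conditions: Dess–Martin periodinane, CH2Cl2, 25 °C
Reagents that add atoms: none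
Why: Dess–Martin oxidation of the secondary alcohol under non-basic conditions, which should leave the enolisable C2 and C4 centers untouched.

**Step 10**
Reactants: 15 (2R,4S)-7,8-bis(benzyloxy)-2-ArB-4-ArT-chroman-3-one
Product: 17 (2R,3R,4S)-7,8-bis(benzyloxy)-2-ArB-4-(7-hydroxy-2,2-diphenyl-1,3-benzodioxol-4-yl)chroman-3-ol (all-cis), via silyl ether alcohol 16 (not isolated)
Conditions: LiBH(CHMeEt)3, THF, −78 °C; MeOH; then n-Bu4NF, 0 → 25 °C
Reagents that add atoms: none
Why: the bulky hydride attacks the ketone from the face opposite the two cis aryl groups and should give the all-cis alcohol (C3, R), the known inversion of 2,3-trans to 2,3-cis flavan-3-ols through the 3-ketone; fluoride then cleaves the aryl silyl ether.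

**Step 11**
Reactants: 18 3,4-bis(benzyloxy)benzaldehyde
Product: 19 methyl (2Z)-3-[3,4-bis(benzyloxy)phenyl]prop-2-enoate
Conditions: (CF3CH2O)2P(O)CH2CO2Me, KN(SiMe3)2, 18-crown-6, THF, −78 °C
Reagents that add atoms: methyl 2-[bis(2,2,2-trifluoroethoxy)phosphoryl]acetate, COC(=O)CP(=O)(OCC(F)(F)F)OCC(F)(F)F
Why: Still–Gennari olefination (Z-selective Horner–Wadsworth–Emmons reaction) of an aromatic aldehyde.

**Step 12**
Reactants: 19 methyl (2Z)-3-[3,4-bis(benzyloxy)phenyl]prop-2-enoate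
Product: 20 methyl (2S,3S)-3-[3,4-bis(benzyloxy)phenyl]oxirane-2-carboxylate (cis)
Conditions: [(S,S)-N,N'-bis(3,5-di-tert-butylsalicylidene)cyclohexane-1,2-diaminato]manganese chloride (trivalent manganese, 5 mol%), NaOCl (aq, pH 11.3), 4-phenylpyridine N-oxide, CH2Cl2, 0 °C
Reagents that add atoms: sodium hypochlorite, [Na+].[O-]Cl
Why: Jacobsen–Katsuki epoxidation of a cis-cinnamate; the (S,S)-salen manganese catalyst delivers oxygen to one face of the Z-alkene and should set both centers (2S,3S) with the cis geometry kept.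

**Step 13**
Reactants: 20 methyl (2S,3S)-3-[3,4-bis(benzyloxy)phenyl]oxirane-2-carboxylate
Product: 21 (2S,3S)-3-[3,4-bis(benzyloxy)phenyl]oxirane-2-carbaldehyde (cis)
Conditions: (Me2CHCH2)2AlH (1.05 equiv), CH2Cl2, −78 °C; aq. KNaC4H4O6
Reagents that add atoms: none
Why: partial reduction of the ester at −78 °C through a stable tetrahedral aluminium alkoxide; the cis-epoxide and both stereocenters are kept.

**Step 14**
Reactants: 17 (2R,3R,4S)-7,8-bis(benzyloxy)-2-ArB-4-(7-hydroxy-2,2-diphenyl-1,3-benzodioxol-4-yl)chroman-3-ol; 21 (2S,3S)-3-[3,4-bis(benzyloxy)phenyl]oxirane-2-carbaldehyde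
Product: 24 protected dimer (2R,3R,4S)-2-ArB-6-[(2R,3R,4S)-7,8-bis(benzyloxy)-2-ArB-3-hydroxychroman-4-yl]-7,8-(diphenylmethylenedioxy)chroman-3,4-diol, via chloromagnesium phenoxide 22 (not isolated), via epoxy diol adduct 23 (not isolated)
Conditions: Me2CHMgCl (1.0 equiv), toluene, 0 °C; then 21 (1.2 equiv), −20 → 40 °C; aqueous work-up at pH 7
Reagents that add atoms: none
Why: Proposed new method: the chloromagnesium phenoxide 22 binds the aldehyde oxygen and the epoxide oxygen of 21 on one magnesium, and its only free ortho carbon (the future C4a; the para carbon carries the upper unit) attacks the carbonyl through a six-membered cyclic transition state, as in the known ortho-specific hydroxyalkylation of magnesium phenoxides with aldehydes (the closest precedent, which includes α-alkoxy aldehydes under chelation control), here extended to a cis-α,β-epoxy aldehyde. Rearomatisation gives 23, whose magnesium phenoxide then opens the magnesium-activated epoxide at the benzylic carbon, so that ring C of the lower unit is closed by a 6-endo-tet epoxide opening (O1–C2) after the intermolecular C4–C4a bond, a formal [3+3] annulation. C4 (S) is set by the chelate, the arene being delivered to the aldehyde face anti to the epoxide C–C bond (Cram-chelate sense, threo carbinol, hence 3,4-trans); C3 (R) is carried over from 21, and C2 (R) arises by inversion of the (S)-configured benzylic epoxide carbon, so the cis-epoxide gives the 2,3-cis ring. The step needs ortho-C-attack over O-alkylation, 6-endo over 5-exo opening and SN2 over SN1 character at C2: the first is secured by the magnesium template in a non-coordinating solvent and the single free ortho position, the second by the 3,4-bis(benzyloxy)phenyl group that makes C2 benzylic, the third by the non-acidic medium with chloride in place of the more nucleophilic bromide. The upper 3-OH stays protonated because one equivalent of base selects the far more acidic phenol.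

**Step 15**
Reactants: 24 protected dimer
Product: 25 CNP0143773.1, (2R,3R,4S)-2-(3,4-dihydroxyphenyl)-6-[(2R,3R,4R)-2-(3,4-dihydroxyphenyl)-3,7,8-trihydroxychroman-4-yl]chroman-3,4,7,8-tetrol
Conditions: H2 (1 atm), Pd(OH)2/C, EtOAc–MeOH, 25 °C
Reagents that add atoms: none
Why: hydrogenolysis of six aryl benzyl ethers and of the diphenylmethylene ketal under neutral conditions, where these bonds should cleave much faster than the secondary benzylic C4–OH and C2–O1 bonds; no stereocenter is touched.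

**Compound list**

1 | 7,8-dihydroxy-2H-chromen-2-one (daphnetin) | O=c1ccc2ccc(O)c(O)c2o1 | starting material
2 | 7,8-bis(benzyloxy)-2H-chromen-2-one | O=c1ccc2ccc(OCc3ccccc3)c(OCc3ccccc3)c2o1 | intermediate
3 | benzene-1,2,3-triol (pyrogallol) | Oc1cccc(O)c1O | starting material
4 | 2,2-diphenyl-1,3-benzodioxol-4-ol | Oc1cccc2OC(c3ccccc3)(c3ccccc3)Oc12 | intermediate
5 | [(2,2-diphenyl-1,3-benzodioxol-4-yl)oxy]tri(propan-2-yl)silane | CC(C)[Si](Oc1cccc2OC(c3ccccc3)(c3ccccc3)Oc12)(C(C)C)C(C)C | intermediate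
6 | {2,2-diphenyl-7-[tri(propan-2-yl)silyloxy]-1,3-benzodioxol-4-yl}lithium | [Li]c1ccc(O[Si](C(C)C)(C(C)C)C(C)C)c2OC(c3ccccc3)(c3ccccc3)Oc12 | intermediate
7 | {2,2-diphenyl-7-[tri(propan-2-yl)silyloxy]-1,3-benzodioxol-4-yl}boronic acid | OB(O)c1ccc(O[Si](C(C)C)(C(C)C)C(C)C)c2OC(c3ccccc3)(c3ccccc3)Oc12 | intermediate
8 | (4R)-7,8-bis(benzyloxy)-4-ArT-chroman-2-one | O=C1C[C@H](c2ccc(O[Si](C(C)C)(C(C)C)C(C)C)c3OC(c4ccccc4)(c4ccccc4)Oc23)c2ccc(OCc3ccccc3)c(OCc3ccccc3)c2O1 | intermediate
9 | 4-bromo-1,2-bis(benzyloxy)benzene | Brc1ccc(OCc2ccccc2)c(OCc2ccccc2)c1 | starting material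
10 | [3,4-bis(benzyloxy)phenyl]lithium | [Li]c1ccc(OCc2ccccc2)c(OCc2ccccc2)c1 | intermediate
11 | (3S)-3-[3,4-bis(benzyloxy)-2-hydroxyphenyl]-1-ArB-3-ArT-propan-1-one | O=C(c1ccc(OCc2ccccc2)c(OCc2ccccc2)c1)C[C@H](c1ccc(O[Si](C(C)C)(C(C)C)C(C)C)c2OC(c3ccccc3)(c3ccccc3)Oc12)c1ccc(OCc2ccccc2)c(OCc2ccccc2)c1O | intermediate
12 | (4S)-7,8-bis(benzyloxy)-2-ArB-4-ArT-4H-chromene | C(c1ccccc1)Oc1ccc(C2=C[C@H](c3ccc(O[Si](C(C)C)(C(C)C)C(C)C)c4OC(c5ccccc5)(c5ccccc5)Oc34)c3ccc(OCc4ccccc4)c(OCc4ccccc4)c3O2)cc1OCc1ccccc1 | intermediate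
13 | C3-borane of 12: [(2S,4S)-7,8-bis(benzyloxy)-2-ArB-4-ArT-chroman-3-yl]borane, boron trans to both aryl groups | C(c1ccccc1)Oc1ccc([C@H]2Oc3c(ccc(OCc4ccccc4)c3OCc3ccccc3)[C@@H](c3ccc(O[Si](C(C)C)(C(C)C)C(C)C)c4OC(c5ccccc5)(c5ccccc5)Oc34)[C@@H]2B)cc1OCc1ccccc1 | intermediate
14 | (2R,3S,4S)-7,8-bis(benzyloxy)-2-ArB-4-ArT-chroman-3-ol (2,3-trans-3,4-trans) | C(c1ccccc1)Oc1ccc([C@H]2Oc3c(ccc(OCc4ccccc4)c3OCc3ccccc3)[C@@H](c3ccc(O[Si](C(C)C)(C(C)C)C(C)C)c4OC(c5ccccc5)(c5ccccc5)Oc34)[C@@H]2O)cc1OCc1ccccc1 | intermediate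
15 | (2R,4S)-7,8-bis(benzyloxy)-2-ArB-4-ArT-chroman-3-one (2,4-cis) | C(c1ccccc1)Oc1ccc([C@H]2Oc3c(ccc(OCc4ccccc4)c3OCc3ccccc3)[C@@H](c3ccc(O[Si](C(C)C)(C(C)C)C(C)C)c4OC(c5ccccc5)(c5ccccc5)Oc34)C2=O)cc1OCc1ccccc1 | intermediate
16 | (2R,3R,4S)-7,8-bis(benzyloxy)-2-ArB-4-ArT-chroman-3-ol (all-cis) | C(c1ccccc1)Oc1ccc([C@H]2Oc3c(ccc(OCc4ccccc4)c3OCc3ccccc3)[C@@H](c3ccc(O[Si](C(C)C)(C(C)C)C(C)C)c4OC(c5ccccc5)(c5ccccc5)Oc34)[C@H]2O)cc1OCc1ccccc1 | intermediate
17 | (2R,3R,4S)-7,8-bis(benzyloxy)-2-ArB-4-(7-hydroxy-2,2-diphenyl-1,3-benzodioxol-4-yl)chroman-3-ol (all-cis) | C(c1ccccc1)Oc1ccc([C@H]2Oc3c(ccc(OCc4ccccc4)c3OCc3ccccc3)[C@@H](c3ccc(O)c4OC(c5ccccc5)(c5ccccc5)Oc34)[C@H]2O)cc1OCc1ccccc1 | intermediate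
18 | 3,4-bis(benzyloxy)benzaldehyde | O=Cc1ccc(OCc2ccccc2)c(OCc2ccccc2)c1 | starting material
19 | methyl (2Z)-3-[3,4-bis(benzyloxy)phenyl]prop-2-enoate | COC(=O)/C=C\c1ccc(OCc2ccccc2)c(OCc2ccccc2)c1 | intermediate
20 | methyl (2S,3S)-3-[3,4-bis(benzyloxy)phenyl]oxirane-2-carboxylate (cis) | COC(=O)[C@H]1O[C@H]1c1ccc(OCc2ccccc2)c(OCc2ccccc2)c1 | intermediate
21 | (2S,3S)-3-[3,4-bis(benzyloxy)phenyl]oxirane-2-carbaldehyde (cis) | O=C[C@H]1O[C@H]1c1ccc(OCc2ccccc2)c(OCc2ccccc2)c1 | intermediate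
22 | chloromagnesium phenoxide of 17 | C(c1ccccc1)Oc1ccc([C@H]2Oc3c(ccc(OCc4ccccc4)c3OCc3ccccc3)[C@@H](c3ccc(O[Mg]Cl)c4OC(c5ccccc5)(c5ccccc5)Oc34)[C@H]2O)cc1OCc1ccccc1 | intermediate
23 | 17 carrying at C6 of its benzodioxole ring (ortho to the phenol) the (S)-hydroxy[(2R,3S)-3-ArB-oxiran-2-yl]methyl group | C(c1ccccc1)Oc1ccc([C@H]2Oc3c(ccc(OCc4ccccc4)c3OCc3ccccc3)[C@@H](c3cc([C@H](O)[C@H]4O[C@H]4c4ccc(OCc5ccccc5)c(OCc5ccccc5)c4)c(O)c4OC(c5ccccc5)(c5ccccc5)Oc34)[C@H]2O)cc1OCc1ccccc1 | intermediate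
24 | (2R,3R,4S)-2-ArB-6-[(2R,3R,4S)-7,8-bis(benzyloxy)-2-ArB-3-hydroxychroman-4-yl]-7,8-(diphenylmethylenedioxy)chroman-3,4-diol | C(c1ccccc1)Oc1ccc([C@H]2Oc3c(ccc(OCc4ccccc4)c3OCc3ccccc3)[C@@H](c3cc4c(c5OC(c6ccccc6)(c6ccccc6)Oc35)O[C@H](c3ccc(OCc5ccccc5)c(OCc5ccccc5)c3)[C@H](O)[C@H]4O)[C@H]2O)cc1OCc1ccccc1 | intermediate
25 | CNP0143773.1, (2R,3R,4S)-2-(3,4-dihydroxyphenyl)-6-[(2R,3R,4R)-2-(3,4-dihydroxyphenyl)-3,7,8-trihydroxychroman-4-yl]chroman-3,4,7,8-tetrol | Oc1ccc([C@H]2Oc3c(ccc(O)c3O)[C@@H](c3cc4c(c(O)c3O)O[C@H](c3ccc(O)c(O)c3)[C@H](O)[C@H]4O)[C@H]2O)cc1O | target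

**Count**

Total steps: 15. Longest linear sequence: 11 steps (3 to 25 through steps 2 to 10, 14 and 15).

**Steps most likely to fail**

Step 14 (Proposed new method). Three things may go wrong: sluggish carbon–carbon bond formation by the hindered phenoxide, poor facial selectivity at the aldehyde, and ionisation of the electron-rich benzylic epoxide with loss of the inversion at C2 or 5-exo closure. The fallback sets out from 17 and returns at 24 and uses known reaction types. Phenol 17 is brominated with N-bromosuccinimide (CH2Cl2, −40 °C) at the one free position ortho to its hydroxyl to give the bromophenol F1. n-BuLi (3.1 equiv, THF, −78 °C) deprotonates both hydroxyls and exchanges bromine for lithium. Addition of 21 at −78 °C, a 1,2-addition of an aryllithium to an α,β-epoxy aldehyde, should give 23 together with its carbinol epimer F2. On warming to 25 °C the lithium phenoxides should close ring C by 6-endo opening of the aryl epoxide, giving 24 and its C4 epimer F3. F3 is then converted into 24 by the acid-catalysed C4 equilibration of 2,3-cis-flavan-3,4-diols to their 3,4-trans isomers (catalytic pyridinium p-toluenesulfonate, acetone–water, 40 °C).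

Step 5. The insertion may be slow with an electron-rich coumarin and a hindered, electron-rich boronic acid, so that protodeboronation outruns the addition. The fallback sets out from 2 and 7 and returns at 8. An oxidative Heck arylation of 2 with 7 (Pd(OAc)2, 1,10-phenanthroline, O2, DMF, 80 °C) should give the 4-arylcoumarin F4. Copper-hydride asymmetric conjugate reduction (Cu(OAc)2·H2O, the enantiomer of DTBM-SEGPHOS that places the aryl group as in 8, (EtO)2MeSiH, t-BuOH, toluene) then sets C4. As is known for 4-arylcoumarins, it is expected to run on to the lactol F5, which Ag2CO3 on Celite (toluene, 80 °C) oxidises to lactone 8.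

Step 15. Over-reduction may occur: hydrogenolysis of the activated benzylic C4–O bond of the lower unit during debenzylation. The fallback sets out from 24 and returns at 25. MnO2 (CH2Cl2, 25 °C) should oxidise only the benzylic C4 hydroxyl of the lower unit to give the 2,3-cis-3-hydroxychroman-4-one F6. Hydrogenolysis (H2, Pd(OH)2/C, EtOAc–MeOH) then removes the benzyl groups and the ketal with no benzylic alcohol present and gives the free phenolic ketone F7. Hydroxyl-directed reduction with Me4NBH(OAc)3 (MeCN–AcOH, −20 °C) delivers hydride from the face of the C3 hydroxyl and should give the 3,4-trans diol 25.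

**Further compounds**

F1 | step 14 | (2R,3R,4S)-7,8-bis(benzyloxy)-2-ArB-4-(6-bromo-7-hydroxy-2,2-diphenyl-1,3-benzodioxol-4-yl)chroman-3-ol | C(c1ccccc1)Oc1ccc([C@H]2Oc3c(ccc(OCc4ccccc4)c3OCc3ccccc3)[C@@H](c3cc(Br)c(O)c4OC(c5ccccc5)(c5ccccc5)Oc34)[C@H]2O)cc1OCc1ccccc1
F2 | step 14 | carbinol epimer of 23, (R)-hydroxy[(2R,3S)-3-ArB-oxiran-2-yl]methyl side chain | C(c1ccccc1)Oc1ccc([C@H]2Oc3c(ccc(OCc4ccccc4)c3OCc3ccccc3)[C@@H](c3cc([C@@H](O)[C@H]4O[C@H]4c4ccc(OCc5ccccc5)c(OCc5ccccc5)c4)c(O)c4OC(c5ccccc5)(c5ccccc5)Oc34)[C@H]2O)cc1OCc1ccccc1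
F3 | step 14 | C4 epimer of 24 in the lower unit (2,3-cis-3,4-cis diol) | C(c1ccccc1)Oc1ccc([C@H]2Oc3c(ccc(OCc4ccccc4)c3OCc3ccccc3)[C@@H](c3cc4c(c5OC(c6ccccc6)(c6ccccc6)Oc35)O[C@H](c3ccc(OCc5ccccc5)c(OCc5ccccc5)c3)[C@H](O)[C@@H]4O)[C@H]2O)cc1OCc1ccccc1
F4 | step 5 | 7,8-bis(benzyloxy)-4-ArT-2H-chromen-2-one | O=c1cc(c2ccc(O[Si](C(C)C)(C(C)C)C(C)C)c3OC(c4ccccc4)(c4ccccc4)Oc23)c2ccc(OCc3ccccc3)c(OCc3ccccc3)c2o1
F5 | step 5 | 7,8-bis(benzyloxy)-4-ArT-chroman-2-ol with the C4 configuration of 8 (both C2 epimers) | OC1C[C@H](c2ccc(O[Si](C(C)C)(C(C)C)C(C)C)c3OC(c4ccccc4)(c4ccccc4)Oc23)c2ccc(OCc3ccccc3)c(OCc3ccccc3)c2O1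
F6 | step 15 | 4-oxo analogue of 24 (lower unit a (2R,3S)-2,3-cis-3-hydroxychroman-4-one) | C(c1ccccc1)Oc1ccc([C@H]2Oc3c(ccc(OCc4ccccc4)c3OCc3ccccc3)[C@@H](c3cc4c(c5OC(c6ccccc6)(c6ccccc6)Oc35)O[C@H](c3ccc(OCc5ccccc5)c(OCc5ccccc5)c3)[C@H](O)C4=O)[C@H]2O)cc1OCc1ccccc1
F7 | step 15 | 4-oxo analogue of 25 (free phenols, lower unit a 2,3-cis-3-hydroxychroman-4-one) | Oc1ccc([C@H]2Oc3c(ccc(O)c3O)[C@@H](c3cc4c(c(O)c3O)O[C@H](c3ccc(O)c(O)c3)[C@H](O)C4=O)[C@H]2O)cc1O
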